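**Assumptions.** Desertorin A as drawn has no stereocentres, so there is no absolute configuration to set. The hindered biaryl axis is unspecified in the SMILES. I assume it forms as a racemate or as rapidly interconverting atropisomers. The target is a 6,8'-linked bicoumarin: two 7-hydroxy-4-methoxy-5-methylcoumarin units joined from C6 of one to C8' of the other.

## Retrosynthesis
- Disconnect the C6–C8' biaryl bond by a Suzuki–Miyaura coupling between an A-ring 6-boronate and a B-ring 8-iodide.
- C8 is the most nucleophilic site of the monomer, so it is halogenated first. On the A ring this Br acts as a blocking group, and it is removed in the last step so that only C6 is coupled.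
- Both halves come from one monomer, 7-hydroxy-4-methoxy-5-methylcoumarin. It is made from orcinol by coumarin ring formation (Pechmann-type) and then selective 4-O-methylation.
- Order of construction: lactone ring, then 4-OMe, then halogenations, then biaryl, then dehalogenation.

## Route

**Step 1**
Reactants: **1** orcinol (5-methylbenzene-1,3-diol); **2** malonic acid
Product: **3** 4,7-dihydroxy-5-methylcoumarin
Conditions: ZnCl2, POCl3, 65 °C
Reagents that add atoms: none (the C3 unit comes from reactant 2; ZnCl2 and POCl3 are promoters)
Why: Pechmann-type condensation, in which acylation of orcinol at C4/C6 (ortho to OH, para to the other OH) followed by lactonisation gives the 5-methyl-7-hydroxy isomer. Nothing stereogenic is formed.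

**Step 2**
Reactants: **3**
Product: **4** 7-hydroxy-4-methoxy-5-methylcoumarin
Conditions: TMSCHN2, MeOH/MeCN, 0 °C to rt
Reagents that add atoms: TMSCHN2, C[Si](C)(C)C=[N+]=[N-] (adds CH3)
Why: The 4-OH is a vinylogous carboxylic acid (pKa about 4–5), so it is methylated selectively by diazoalkane, while the 7-ArOH (pKa about 8) is left alone. This is an O-methylation.

**Step 3**
Reactants: **4**
Product: **5** 8-bromo-7-hydroxy-4-methoxy-5-methylcoumarin
Conditions: NBS (1.0 equiv), MeCN, 0 °C
Reagents that add atoms: NBS, O=C1CCC(=O)N1Br (adds Br)
Why: Electrophilic aromatic bromination of the phenol ring goes ortho to OH. C8 is favoured over C6 because C6 is flanked by the 5-Me and 7-OH.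

**Step 4**
Reactants: **5**
Product: **6** 8-bromo-7-hydroxy-6-iodo-4-methoxy-5-methylcoumarin
Conditions: NIS (1.2 equiv), cat. TFA, MeCN, 40 °C
Reagents that add atoms: NIS, O=C1CCC(=O)N1I (adds I)
Why: The only remaining ortho position of the phenol is C6, so iodination there is regiochemically unambiguous (electrophilic iodination).

**Step 5**
Reactants: **6**
Product: **7** 8-bromo-7-hydroxy-4-methoxy-5-methyl-6-(4,4,5,5-tetramethyl-1,3,2-dioxaborolan-2-yl)coumarin
Conditions: B2pin2 (1.2 equiv), PdCl2(dppf) (5 mol%), KOAc, dioxane, 80 °C
Reagents that add atoms: B2pin2, CC1(C)OB(OC1(C)C)B1OC(C)(C)C(C)(C)O1 (adds Bpin)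
Why: Miyaura borylation reacts at the C–I bond in preference to the C–Br bond.

**Step 6**
Reactants: **4**
Product: **8** 7-hydroxy-8-iodo-4-methoxy-5-methylcoumarin
Conditions: NIS (1.05 equiv), MeCN, 0 °C to rt
Reagents that add atoms: NIS, O=C1CCC(=O)N1I (adds I)
Why: The same C8-selective electrophilic halogenation as in Step 3, using iodine so that the coupling in Step 7 can discriminate I from Br.

**Step 7**
Reactants: **7** (1.3 equiv); **8** (1.0 equiv)
Product: **9** 8-bromo-6-[7'-hydroxy-4'-methoxy-5'-methylcoumarin-8'-yl]-7-hydroxy-4-methoxy-5-methylcoumarin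
Conditions: Pd2(dba)3, SPhos, K3PO4, dioxane/H2O (5:1), 90 °C
Reagents that add atoms: none
Why: Suzuki–Miyaura coupling, where the electron-rich biaryl phosphine handles the tetra-ortho-substituted biaryl. The aryl iodide reacts in preference to the blocking C8–Br of the boronate. The axis forms without control, as assumed above.

**Step 8**
Reactants: **9**
Product: **10** desertorin A
Conditions: Pd(OAc)2, PPh3, HCO2Na, DMF, 80 °C
Reagents that add atoms: none (formate supplies only H)
Why: Pd-catalysed hydrodehalogenation removes the blocking Br. The lactone, the 4-OMe vinylogous ester, the free phenols and the C3=C4 alkene are untouched by Pd–H/formate. This gives the target.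

## Compound list
1 | orcinol | Cc1cc(O)cc(O)c1 | starting material
2 | malonic acid | OC(=O)CC(=O)O | starting material
3 | 4,7-dihydroxy-5-methylcoumarin | Cc1cc(O)cc2oc(=O)cc(O)c12 | intermediate
4 | 7-hydroxy-4-methoxy-5-methylcoumarin | COc1cc(=O)oc2cc(O)cc(C)c12 | intermediate
5 | 8-bromo-7-hydroxy-4-methoxy-5-methylcoumarin | COc1cc(=O)oc2c(Br)c(O)cc(C)c12 | intermediate
6 | 8-bromo-7-hydroxy-6-iodo-4-methoxy-5-methylcoumarin | COc1cc(=O)oc2c(Br)c(O)c(I)c(C)c12 | intermediate
7 | 8-bromo-6-Bpin-7-hydroxy-4-methoxy-5-methylcoumarin | COc1cc(=O)oc2c(Br)c(O)c(B3OC(C)(C)C(C)(C)O3)c(C)c12 | intermediate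
8 | 7-hydroxy-8-iodo-4-methoxy-5-methylcoumarin | COc1cc(=O)oc2c(I)c(O)cc(C)c12 | intermediate
9 | 8-bromo-6,8'-bicoumarin (Br-blocked biaryl) | COc1cc(=O)oc2c(Br)c(O)c(-c3c(O)cc(C)c4c(OC)cc(=O)oc34)c(C)c12 | intermediate
10 | desertorin A | COc1cc(=O)oc2cc(O)c(-c3c(O)cc(C)c4c(OC)cc(=O)oc34)c(C)c12 | target

**Total steps:** 8
**Longest linear sequence:** 7 (Steps 1, 2, 3, 4, 5, 7, 8); Step 6 is a parallel branch from 4.

## Three steps most likely to fail
1. **Step 7 (hindered Suzuki coupling).** Risks are protodeboronation of the ortho-OH boronate, the tetra-ortho-substituted product, and loss of I/Br discrimination.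
   Fallback: tether the two 7-OH groups as a methylene acetal (7-O–CH2–O-7'), using the B-ring iodide 8 and the A-ring 8-bromo-6-H compound 5, then close the biaryl bond by intramolecular Pd direct arylation. The Br at C8 blocks the wrong site, and cleaving the acetal gives the diphenol.
2. **Step 4 (C6 iodination).** The hindered C6 position competes with the nucleophilic C3 of the 4-methoxy-enone.
   Fallback: install both halogens at the orcinol stage. Make 2-bromoorcinol by sulfonation, bromination and desulfonation, then iodinate at C4. Pechmann condensation can then only close at C6, giving 6 directly with no C3 competition.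
3. **Step 8 (hydrodebromination).** Over-reduction of the coumarin C3=C4 alkene, or incomplete C–Br removal.
   Fallback: switch mechanism to a radical or photoredox dehalogenation (Hantzsch ester with an Ir or organic photocatalyst under blue light, or Bu3SnH/AIBN), which leaves the alkene untouched.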